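**Retrosynthetic overview**

1. Feature: C1 (ketone) and C6 (lactone carbinol) lie 1,6 across the ten-membered ring with the (4Z)-C4=C5 olefin between them. A C1–C6 bond therefore turns the macrocycle into a cyclohexene (ring A: C1–C6) cis-fused to a cyclohexane (ring B: C1, C10, C9, C8, C7, C6) whose two ring-fusion carbons carry a glycol.
2. Target ⇐ (4Z)-ene-1,6-dione by C6 reduction, 6,12-lactonisation, methylenation at C11, O8 angelate and O9 acetate; the dione ⇐ glycol cleavage of the C1–C6 bond of the cis-bicyclo[4.4.0]dec-4-ene-1,6-diol.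
3. Bicyclic diol ⇐ ring A by ring-closing metathesis (C4=C5) of a C6 vinyl carbinol with a C3 isopropenyl ketone; both arms are added from the α face to C1 and C6 ketones made from a C1=C6 olefin.
4. Ring B ⇐ toluene cis-dihydrodiol (C8, C9, C10 with C14): syn-vinyl epoxide, then Pd-catalysed cis-1,4 opening with a phosphonoacetate sets C7 and C10.
5. Ring order: ring B (chiral pool) → ring A (metathesis) → ten-membered ring (C1–C6 scission) → γ-lactone.

Key step: step 16

Remark: germacrane numbering is used throughout; β is the face of the carbocycle that carries O8 and O9, α the opposite face.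
Remark: the bromohydrin of step 2 is assumed to be 1β-hydroxy-10α-bromo; the other trans-bromohydrin would close to the same epoxide.
Remark: C11 is an inconsequential epimer mixture from step 3 to step 17 (no descriptor in the SMILES) and becomes trigonal in step 18; the carbinol configurations at C1 and C6 that exist between steps 5 and 15 are transient.
Remark: the free C6 carbinols formed in steps 5 and 9 are γ-hydroxy esters and are carried on without delay so that the hindered α-phosphono ester does not lactonise.

Step 1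
Reactants: 1 (1S,2R)-3-methylcyclohexa-3,5-diene-1,2-diol
Product: 2 8,9-O-isopropylidene acetal of 1
Conditions: 2,2-dimethoxypropane, TsOH (cat.), CH2Cl2, 0 °C
Reagents that add atoms: 2,2-dimethoxypropane, COC(C)(C)OC
Why: Acid-catalysed transketalisation (acetonide formation) of the cis-diol touches no stereocentre and blocks the β face of ring B for the later steps.

Step 2
Reactants: 2 8,9-O-isopropylidene acetal of 1
Product: 4 1β,10β-epoxide of diene 2 (oxirane syn to the acetonide), via bromohydrin 3 (not isolated)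
Conditions: NBS, THF/H2O (4:1), 0 °C; then NaOH (aq), 0 °C
Reagents that add atoms: water, O
Why: Bromohydrin formation and Williamson ring closure: the bromonium ion should form on the more electron-rich trisubstituted C10=C1 olefin anti to the acetonide, water opens it from the β face and base closes the oxirane on the β face, which sets C10 (O10 β, C14 α) as in the known bromohydrin route to syn-epoxides of arene cis-diol acetonides.

Step 3
Reactants: 4 1β,10β-epoxide; 5 trimethyl phosphonoacetate
Product: 6 ring-B allylic alcohol with 7β-CH(PO(OMe)2)CO2Me, 10β-OH and C1=C6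
Conditions: Pd(PPh3)4 (5 mol %), 5 (1.5 equiv), THF, 25–40 °C
Reagents that add atoms: 5 trimethyl phosphonoacetate, COC(=O)CP(=O)(OC)OC
Why: Tsuji–Trost opening of a vinyl epoxide: zerovalent palladium ionises the allylic C1–O bond from the α face, the alkoxide deprotonates 5 and the soft carbanion attacks the distal terminus C7 anti to palladium (net retention), so C7 is set with C11 β, cis to O10 and to the acetonide.

Step 4
Reactants: 6 allylic alcohol
Product: 7 10-O-methoxymethyl ether of 6
Conditions: MOMCl, iPr2NEt, Bu4NI (cat.), ClCH2CH2Cl, 50 °C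
Reagents that add atoms: chloromethyl methyl ether, COCCl
Why: Iodide-assisted O-alkylation of the tertiary allylic alcohol caps O10, so that no second free 1,2-diol or α-ketol can arise later.

Step 5
Reactants: 7 MOM ether
Product: 8 1α,6α-diol
Conditions: OsO4 (5 mol %), NMO, acetone/H2O (5:1), 20 °C
Reagents that add atoms: N-methylmorpholine N-oxide, C[N+]1([O-])CCOCC1; water, O
Why: Upjohn dihydroxylation should occur on the α face of the C1=C6 olefin, anti to the allylic OMOM group, the C7 side chain and the acetonide; both new centres are oxidised later.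

Step 6
Reactants: 8 1α,6α-diol
Product: 9 6-O-triethylsilyl ether of 8
Conditions: Et3SiCl (1.05 equiv), imidazole, CH2Cl2, −40 → 0 °C
Reagents that add atoms: chlorotriethylsilane, CC[Si](Cl)(CC)CC
Why: Selective silylation of the equatorial C6 hydroxyl is expected, since the axial C1 hydroxyl lies beside the quaternary C10.

Step 7
Reactants: 9 6-O-triethylsilyl ether
Product: 10 C1 ketone
Conditions: Dess–Martin periodinane, CH2Cl2, 0 → 20 °C
Reagents that add atoms: none
Why: Dess–Martin oxidation of the only free secondary alcohol gives the C1 ketone under non-basic conditions that leave the acetals and the silyl ether intact.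

Step 8
Reactants: 10 C1 ketone; 11 4-acetylmorpholine
Product: 12 aldol adduct with 1β-OH and the 1α-CH2C(=O)-morpholine arm
Conditions: LiN(iPr)2 (3.5 equiv), 11 (3.5 equiv), THF, −78 °C; then 10, −78 °C; NH4Cl (aq)
Reagents that add atoms: 11 4-acetylmorpholine, CC(=O)N1CCOCC1
Why: Aldol addition of the lithium amide enolate should take place axially on the α face of the C1 carbonyl, antiperiplanar to the axial C10–OMOM bond (Felkin–Anh model) and away from the acetonide, giving the 1β-carbinol, while the phosphonoacetate is masked as its anion.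

Step 9
Reactants: 12 aldol adduct
Product: 13 1β,6α-diol (6-O-desilylated)
Conditions: HF·pyridine, pyridine/THF, 0 °C
Reagents that add atoms: none
Why: Fluoride cleavage of the secondary triethylsilyl ether spares the MOM ether and the acetonide, and the tertiary amide cannot lactonise onto O6.

Step 10
Reactants: 13 1β,6α-diol
Product: 14 C6 ketone
Conditions: Dess–Martin periodinane, CH2Cl2, 0 °C
Reagents that add atoms: none
Why: Dess–Martin oxidation of the only secondary alcohol gives the C6 ketone without base, which avoids β-elimination of O8 and epimerisation at C7.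

Step 11
Reactants: 14 C6 ketone; 15 vinylmagnesium bromide
Product: 16 6β-hydroxy-6α-vinyl carbinol (1β,6β-cis-diol)
Conditions: CH2=CHMgBr (4 equiv), CeCl3 (anhydrous), THF, −78 °C; NH4Cl (aq) at −78 °C
Reagents that add atoms: 15 vinylmagnesium bromide, C=C[Mg]Br
Why: Organocerium 1,2-addition: the weakly basic vinylcerium reagent should add to the enolisable ketone (not to the tertiary amide) equatorially from the α face, because the β face is screened by the syn-axial O8 and O10 groups and the acetonide, giving the cis-diol with a gauche C2 arm and C5 vinyl group.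

Step 12
Reactants: 16 vinyl carbinol; 17 isopropenylmagnesium bromide
Product: 18 isopropenyl ketone (C3 ketone)
Conditions: CH2=C(CH3)MgBr (6 equiv), THF, 0 → 20 °C; NH4Cl (aq)
Reagents that add atoms: 17 isopropenylmagnesium bromide, CC(=C)[Mg]Br
Why: Acyl substitution of the morpholine amide by the Grignard reagent proceeds through a stable tetrahedral adduct and should stop at the ketone, the phosphonoacetate being protected as its magnesium enolate.

Step 13
Reactants: 18 isopropenyl ketone
Product: 19 cis-fused bicyclo[4.4.0]dec-4-en-3-one 1β,6β-diol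
Conditions: second-generation Grubbs catalyst RuCl2(=CHPh)(PCy3)(H2IMes) (10 mol %), CH2Cl2 (0.005 M), 40 °C
Reagents that add atoms: none
Why: Ring-closing metathesis of the C6 vinyl group with the isopropenyl ketone should close ring A as a trisubstituted cyclohexenone (C4=C5), whose ring olefin can only be cis.

Step 14
Reactants: 19 bicyclic enone
Product: 21 3β-alcohol (1β,3β,6β-triol), via diethylborinate 20 (not isolated)
Conditions: Et2BOMe, THF/MeOH (4:1), −78 °C; NaBH4, −78 °C; AcOH, then MeOH evaporation
Reagents that add atoms: none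
Why: Narasaka–Prasad reduction: boron bridges the 1β-hydroxyl (axial on ring A) and the C3 carbonyl and external hydride should add from the α face, giving the cis-1,3-diol and so setting C3.

Step 15
Reactants: 21 3β-alcohol
Product: 22 3-O-tert-butyldimethylsilyl ether (key precursor)
Conditions: tBuMe2SiOTf, 2,6-lutidine, CH2Cl2, −78 °C
Reagents that add atoms: tert-butyldimethylsilyl triflate, CC(C)(C)[Si](C)(C)OS(=O)(=O)C(F)(F)F
Why: Silylation at −78 °C should take the only secondary hydroxyl and leave the two tertiary ring-fusion hydroxyls free for the cleavage.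

Step 16
Reactants: 22 cis-1β,6β-dihydroxybicyclo[4.4.0]dec-4-ene
Product: 23 (4Z)-cyclodec-4-ene-1,6-dione
Conditions: Pb(OAc)4 (1.1 equiv), CH2Cl2, −20 → 0 °C, 20 min; cold filtration through Celite; used at once
Reagents that add atoms: none
Why: Criegee glycol cleavage: tetravalent lead exchanges two acetates for the gauche 1β,6β-hydroxyls to give a five-membered cyclic lead diester, which fragments in one concerted two-electron step that breaks the C1–C6 σ bond, forms the C1 and C6 carbonyls and releases Pb(OAc)2. The closest known reaction is the Pb(OAc)4 or NaIO4 cleavage of cis-bicyclo[4.4.0]decane-1,6-diols to cyclodecane-1,6-diones. No ring is closed by bond formation; the ten-membered ring is unveiled by scission of the bond shared by rings A and B, so its mode of formation is ring expansion of the bicycle. No stereocentre is made: C1 and C6 become trigonal, C3, C7, C8, C9 and C10 are untouched, and the C4=C5 geometry is inherited as Z from the cyclohexene. The only selectivity needed is chemoselectivity for the free glycol, secured because O10 is a MOM ether, O8 and O9 are in the acetonide and O3 is silylated, so no other free 1,2-diol or α-ketol is present. The dione is kept cold and neutral and reduced at once, which should forestall transannular aldol reaction, C7 epimerisation and β-elimination of O8 or O3.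

Step 17
Reactants: 23 (4Z)-cyclodec-4-ene-1,6-dione
Product: 25 11-(dimethoxyphosphoryl) 6α,12-lactone (trans-fused), via 6α-hydroxy ester 24 (not isolated)
Conditions: NaBH4 (1.0 equiv), CeCl3·7H2O, MeOH/CH2Cl2, −78 °C; then PPTS (cat.), benzene, 45 °C
Reagents that add atoms: none
Why: Luche 1,2-reduction should take the conjugated C6 carbonyl in preference to the hindered α-quaternary C1 ketone, with hydride adding anti to the C7 side chain (Felkin–Anh model) to give the 6α-carbinol, which closes under mild acid to the trans-fused γ-lactone.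

Step 18
Reactants: 25 α-phosphono lactone; 26 formaldehyde
Product: 27 α-methylene 6α,12-lactone
Conditions: HCHO (37 % aq), K2CO3, THF, 0 → 20 °C
Reagents that add atoms: 26 formaldehyde, C=O
Why: Horner–Wadsworth–Emmons olefination of the α-phosphono lactone with formaldehyde installs the exocyclic C11=C13 methylene under mild carbonate base.

Step 19
Reactants: 27 α-methylene lactone
Product: 28 8β,9β,10β-triol (3-O-silyl)
Conditions: Me2BBr, CH2Cl2, −78 °C; then NaHCO3 (aq)/THF
Reagents that add atoms: none
Why: Lewis-acid acetal cleavage: Me2BBr should open the MOM ether and the isopropylidene ketal at −78 °C, while the silyl ether, the lactone and the enoate are stable.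

Step 20
Reactants: 28 triol; 29 angelic acid
Product: 30 8-O-angelate
Conditions: 29, 2,4,6-trichlorobenzoyl chloride, Et3N, toluene, 20 °C; then 28, toluene, 70 °C (no DMAP)
Reagents that add atoms: 29 angelic acid, C/C=C(/C)C(=O)O
Why: Yamaguchi-type esterification through the mixed anhydride without DMAP should keep the Z geometry of the angeloyl group and acylate the less hindered O8 hydroxyl, O9 being shielded by the quaternary C10 and the tertiary O10 hydroxyl being inert.

Step 21
Reactants: 30 8-O-angelate
Product: 31 9-O-acetyl-8-O-angeloyl 3-O-silyl ether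
Conditions: Ac2O, pyridine, DMAP (cat.), CH2Cl2, 0 → 20 °C
Reagents that add atoms: acetic anhydride, CC(=O)OC(C)=O
Why: DMAP-catalysed acetylation should take the remaining secondary hydroxyl (O9), the tertiary α-ketol hydroxyl at C10 being unreactive under these conditions.

Step 22
Reactants: 31 silyl ether
Product: 32 CNP0308559.2
Conditions: HF·pyridine, THF, 0 → 20 °C
Reagents that add atoms: none
Why: Fluoride desilylation under mildly acidic conditions should free O3 without touching the esters, the α-methylene lactone or the β-hydroxy ketone.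

**Compound list**

1 | (1S,2R)-3-methylcyclohexa-3,5-diene-1,2-diol (carbinol carbons become C8 and C9, the methyl-bearing carbon C10) | O[C@H]1C=CC=C(C)[C@H]1O | starting material
2 | 8,9-O-isopropylidene acetal of 1 (diene C10(CH3)=C1, C6=C7; acetonide β) | C1=C(C)[C@@H](OC2(C)C)[C@@H](O2)C=C1 | intermediate
3 | bromohydrin of 2: 10α-bromo-1β-hydroxy, C6=C7 kept | O[C@H]1[C@@](Br)(C)[C@@H](OC2(C)C)[C@@H](O2)C=C1 | intermediate
4 | 1β,10β-epoxide of 2 (oxirane syn to the acetonide, C14 α, C6=C7 kept) | [C@H]1(O3)[C@]3(C)[C@@H](OC2(C)C)[C@@H](O2)C=C1 | intermediate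
5 | trimethyl phosphonoacetate | COC(=O)CP(=O)(OC)OC | starting material
6 | ring-B cyclohex-1(6)-ene: 10β-hydroxy-10α-methyl, 8β,9β-isopropylidenedioxy, 7β-CH(PO(OMe)2)CO2Me | C1=C[C@@](C)(O)[C@@H](OC2(C)C)[C@@H](O2)[C@H]1C(C(=O)OC)P(=O)(OC)OC | intermediate
7 | 10-O-methoxymethyl ether of 6 | C1=C[C@@](C)(OCOC)[C@@H](OC2(C)C)[C@@H](O2)[C@H]1C(C(=O)OC)P(=O)(OC)OC | intermediate
8 | 1α,6α-diol from 7 | O[C@@H]1[C@H](O)[C@@](C)(OCOC)[C@@H](OC2(C)C)[C@@H](O2)[C@H]1C(C(=O)OC)P(=O)(OC)OC | intermediate
9 | 6-O-triethylsilyl ether of 8 (1α-OH free) | CC[Si](CC)(CC)O[C@@H]1[C@H](O)[C@@](C)(OCOC)[C@@H](OC2(C)C)[C@@H](O2)[C@H]1C(C(=O)OC)P(=O)(OC)OC | intermediate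
10 | C1 ketone (6α-OSiEt3) | CC[Si](CC)(CC)O[C@@H]1C(=O)[C@@](C)(OCOC)[C@@H](OC2(C)C)[C@@H](O2)[C@H]1C(C(=O)OC)P(=O)(OC)OC | intermediate
11 | 4-acetylmorpholine | CC(=O)N1CCOCC1 | starting material
12 | aldol adduct: 1β-hydroxy, 1α-CH2C(=O)-morpholin-4-yl, 6α-OSiEt3 | CC[Si](CC)(CC)O[C@@H]1[C@@](CC(=O)N3CCOCC3)(O)[C@@](C)(OCOC)[C@@H](OC2(C)C)[C@@H](O2)[C@H]1C(C(=O)OC)P(=O)(OC)OC | intermediate
13 | 1β,6α-diol from 12 | O[C@@H]1[C@@](CC(=O)N3CCOCC3)(O)[C@@](C)(OCOC)[C@@H](OC2(C)C)[C@@H](O2)[C@H]1C(C(=O)OC)P(=O)(OC)OC | intermediate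
14 | C6 ketone (1β-OH) | O=C1[C@@](CC(=O)N3CCOCC3)(O)[C@@](C)(OCOC)[C@@H](OC2(C)C)[C@@H](O2)[C@H]1C(C(=O)OC)P(=O)(OC)OC | intermediate
15 | vinylmagnesium bromide | C=C[Mg]Br | starting material
16 | 6β-hydroxy-6α-vinyl carbinol (1β,6β-cis-diol, C2 arm and vinyl both α) | C=C[C@]1(O)[C@@](CC(=O)N3CCOCC3)(O)[C@@](C)(OCOC)[C@@H](OC2(C)C)[C@@H](O2)[C@H]1C(C(=O)OC)P(=O)(OC)OC | intermediate
17 | isopropenylmagnesium bromide | CC(=C)[Mg]Br | starting material
18 | isopropenyl ketone: 1α-CH2C(=O)C(CH3)=CH2, 6α-vinyl, 1β,6β-diol | C=C[C@]1(O)[C@@](CC(=O)C(C)=C)(O)[C@@](C)(OCOC)[C@@H](OC2(C)C)[C@@H](O2)[C@H]1C(C(=O)OC)P(=O)(OC)OC | intermediate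
19 | cis-fused bicyclo[4.4.0]dec-4-en-3-one 1β,6β-diol (ring A: C4(CH3)=C5) | O[C@@]12C=C(C)C(=O)C[C@]1(O)[C@@](C)(OCOC)[C@@H](OC3(C)C)[C@@H](O3)[C@H]2C(C(=O)OC)P(=O)(OC)OC | intermediate
20 | 1-O-diethylborinate of 19 (boron chelated to the C3 carbonyl) | O[C@@]12C=C(C)C(=O)C[C@]1(OB(CC)CC)[C@@](C)(OCOC)[C@@H](OC3(C)C)[C@@H](O3)[C@H]2C(C(=O)OC)P(=O)(OC)OC | intermediate
21 | 3β-alcohol (1β,3β,6β-triol) | O[C@@]12C=C(C)[C@@H](O)C[C@]1(O)[C@@](C)(OCOC)[C@@H](OC3(C)C)[C@@H](O3)[C@H]2C(C(=O)OC)P(=O)(OC)OC | intermediate
22 | key precursor: cis-1β,6β-dihydroxybicyclo[4.4.0]dec-4-ene, 3β-OTBS, 10β-OMOM, 8β,9β-acetonide, 7β-CH(PO(OMe)2)CO2Me | O[C@@]12C=C(C)[C@@H](O[Si](C)(C)C(C)(C)C)C[C@]1(O)[C@@](C)(OCOC)[C@@H](OC3(C)C)[C@@H](O3)[C@H]2C(C(=O)OC)P(=O)(OC)OC | intermediate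
23 | (4Z)-cyclodec-4-ene-1,6-dione, substituents as in 22 | O=C1/C=C(/C)[C@@H](O[Si](C)(C)C(C)(C)C)CC(=O)[C@@](C)(OCOC)[C@@H](OC2(C)C)[C@@H](O2)[C@H]1C(C(=O)OC)P(=O)(OC)OC | intermediate
24 | 6α-hydroxy ester (C1 ketone kept) | O[C@@H]1/C=C(/C)[C@@H](O[Si](C)(C)C(C)(C)C)CC(=O)[C@@](C)(OCOC)[C@@H](OC2(C)C)[C@@H](O2)[C@H]1C(C(=O)OC)P(=O)(OC)OC | intermediate
25 | 11-(dimethoxyphosphoryl) trans-fused 6α,12-lactone | COP(=O)(OC)C1C(=O)O[C@@H]2/C=C(/C)[C@@H](O[Si](C)(C)C(C)(C)C)CC(=O)[C@@](C)(OCOC)[C@@H](OC3(C)C)[C@@H](O3)[C@@H]12 | intermediate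
26 | formaldehyde | C=O | starting material
27 | α-methylene 6α,12-lactone (3-O-TBS, 10-O-MOM, 8,9-acetonide) | C=C1C(=O)O[C@@H]2/C=C(/C)[C@@H](O[Si](C)(C)C(C)(C)C)CC(=O)[C@@](C)(OCOC)[C@@H](OC3(C)C)[C@@H](O3)[C@@H]12 | intermediate
28 | 8β,9β,10β-triol (3-O-TBS) | C=C1C(=O)O[C@@H]2/C=C(/C)[C@@H](O[Si](C)(C)C(C)(C)C)CC(=O)[C@@](C)(O)[C@@H](O)[C@@H](O)[C@@H]12 | intermediate
29 | angelic acid, (Z)-2-methylbut-2-enoic acid | C/C=C(/C)C(=O)O | starting material
30 | 8-O-angelate of 28 | C=C1C(=O)O[C@@H]2/C=C(/C)[C@@H](O[Si](C)(C)C(C)(C)C)CC(=O)[C@@](C)(O)[C@@H](O)[C@@H](OC(=O)/C(C)=C\C)[C@@H]12 | intermediate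
31 | 9-O-acetyl-8-O-angeloyl 3-O-TBS ether | C=C1C(=O)O[C@@H]2/C=C(/C)[C@@H](O[Si](C)(C)C(C)(C)C)CC(=O)[C@@](C)(O)[C@@H](OC(C)=O)[C@@H](OC(=O)/C(C)=C\C)[C@@H]12 | intermediate
32 | CNP0308559.2 | C=C1C(=O)O[C@@H]2/C=C(/C)[C@@H](O)CC(=O)[C@@](C)(O)[C@@H](OC(C)=O)[C@@H](OC(=O)/C(C)=C\C)[C@@H]12 | target

**Step count and risks**

Total step count: 22. Longest linear sequence: 22 steps from 1.

Steps most likely to fail:

Step 16. The cyclic lead diester may form slowly at the crowded ditertiary glycol, or not at all if step 11 had delivered the vinyl group to the β face and the glycol were trans-diaxial. The cleavage would then stall while the dione already formed is exposed to acetic acid and lead salts and is lost by transannular aldol reaction or β-elimination. The fallback sets out from diol 22 and replaces the two-electron cyclic pathway by alkoxy-radical fragmentation (PhI(OAc)2, I2, CH2Cl2, visible light, 0 °C). One tertiary hydroxyl is O-iodinated and homolysed, and β-scission of the C1–C6 bond gives the C1 ketone and a tertiary allylic α-hydroxyalkyl radical at C6, which is oxidised to the ketone. This needs neither a cyclic intermediate nor a cis glycol and comes back to the route at dione 23. No compound outside the compound list is made on this way, which the label F0 records.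

Step 17. Hydride delivery to the C6 carbonyl of the flexible ten-membered ring may show poor or reversed facial selectivity, giving the 6β-carbinol, which would close to the cis-fused lactone. The fallback sets out from dione 23 and corrects C6 by inversion. The Luche reduction is run as before but the acid treatment is omitted, which should give the 6β-hydroxy ester F1, isolated cold. Mitsunobu reaction (PPh3, DIAD, 4-nitrobenzoic acid, toluene, 0 °C) then displaces the activated allylic hydroxyl with inversion to give the 6α-(4-nitrobenzoate) F2. K2CO3 in MeOH at 0 °C removes the benzoate and the freed 6α-alkoxide closes onto the methyl ester, which comes back to the route at lactone 25.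

Step 20. The heating needed for direct angeloylation may erode the site selectivity between O8 and O9, cause over-acylation and isomerise the angeloyl group from Z to E. The fallback sets out from triol 28 and uses a silyl relay. Et3SiOTf and 2,6-lutidine at −78 °C should silylate only the less hindered O8 to give the 8-O-triethylsilyl ether F3. Ac2O with DMAP then gives the 9-O-acetyl-8-O-triethylsilyl ether F4. HF·pyridine in pyridine/THF at −20 °C removes the triethylsilyl group in the presence of the tert-butyldimethylsilyl ether and gives the 9-O-acetyl-8-alcohol F5. Angeloylation with the mixed anhydride of step 20 then meets a single free secondary hydroxyl and comes back to the route at diester 31.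

**Further compounds**

F0 | step 16 | none | none
F1 | step 17 | 6β-hydroxy ester | O[C@H]1/C=C(/C)[C@@H](O[Si](C)(C)C(C)(C)C)CC(=O)[C@@](C)(OCOC)[C@@H](OC2(C)C)[C@@H](O2)[C@H]1C(C(=O)OC)P(=O)(OC)OC
F2 | step 17 | 6α-(4-nitrobenzoate) | O=C(O[C@@H]1/C=C(/C)[C@@H](O[Si](C)(C)C(C)(C)C)CC(=O)[C@@](C)(OCOC)[C@@H](OC2(C)C)[C@@H](O2)[C@H]1C(C(=O)OC)P(=O)(OC)OC)c1ccc(cc1)[N+](=O)[O-]
F3 | step 20 | 8-O-triethylsilyl ether | C=C1C(=O)O[C@@H]2/C=C(/C)[C@@H](O[Si](C)(C)C(C)(C)C)CC(=O)[C@@](C)(O)[C@@H](O)[C@@H](O[Si](CC)(CC)CC)[C@@H]12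
F4 | step 20 | 9-O-acetyl-8-O-triethylsilyl ether | C=C1C(=O)O[C@@H]2/C=C(/C)[C@@H](O[Si](C)(C)C(C)(C)C)CC(=O)[C@@](C)(O)[C@@H](OC(C)=O)[C@@H](O[Si](CC)(CC)CC)[C@@H]12
F5 | step 20 | 9-O-acetyl-8-alcohol | C=C1C(=O)O[C@@H]2/C=C(/C)[C@@H](O[Si](C)(C)C(C)(C)C)CC(=O)[C@@](C)(O)[C@@H](OC(C)=O)[C@@H](O)[C@@H]12
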